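Numbering: both halves are numbered as phthalides. The unprimed half holds cyclohexene ring A (C3a, C4 to C7, C7a). The primed six-membered ring C3a'–C7a' lies inside the bicyclo[2.2.2]octene. Ring B is C6–C7–C4'–C5'–C6'–C7'. The halves are joined through C6–C7' and C7–C4'.
Cuts, in retrosynthetic order: (a) O2–C3, C7a–C1 and C3a–C3 of the unprimed lactone, back to a C7a ketone masked as a ketal; (b) C6'–OH back to a ketone and O2'–C3' back to a keto ester; (c) C7'–C7a' and C4'–C3a', which leaves a cis-decalin enone and a C8 bromo ene keto ester; (d) C6–C7' and C7–C4' of ring B by a Diels–Alder disconnection.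
Enabling feature: with C6' as a ketone, C5' is its α-carbon, and C3a' is the β-carbon of the C1' ester. The C7a'=C3a' bridge alkene can therefore be stored as an extra C5'–C3a' cyclopropane bond, which an ester enolate at C7a' can expel again.
Forward order of rings: ring A is bought as cyclohexenone, and ring B comes from a Diels–Alder reaction. The primed six-membered ring and the cyclopropane are then closed in one flask. The cyclopropane is opened to the bicyclo[2.2.2]octene, then the primed lactone is closed, then the unprimed lactone.
Stereochemistry: C6 and C7 come from a catalytic enantioselective Diels–Alder reaction. C7' and C4' come from attack on the convex face of the cis-decalin. C6' comes from hydride delivery on the alkene side of the bicyclic ketone. Both butylidene groups become Z through allylic strain.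

Key step: step 8

Assumption: the sense of induction in step 2 is taken from the α-C–H···O binding model for s-trans enones on the (S)-diphenylprolinol-derived boron cation. If the antipode were to form, the catalyst from (R)-diphenylprolinol would be used with no other change.

Step 1
Reactants: 1 but-3-en-2-one
Product: 2 2-(triisopropylsilyloxy)buta-1,3-diene
Conditions: TIPSOTf, Et3N, Et2O, 0 °C to rt
Reagents that add atoms: triisopropylsilyl trifluoromethanesulfonate, CC(C)[Si](C(C)C)(C(C)C)OS(=O)(=O)C(F)(F)F
Why: Soft enolisation and O-silylation of a methyl enone with a silyl triflate and an amine is the standard preparation of 2-silyloxy dienes, and the bulky silyl group is chosen to survive the acidic catalyst of step 2.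

Step 2
Reactants: 2 2-(triisopropylsilyloxy)buta-1,3-diene; 3 cyclohex-2-en-1-one
Product: 4 (4aR,8aS)-6-(triisopropylsilyloxy)-3,4,4a,5,8,8a-hexahydronaphthalen-1(2H)-one (cis-fused)
Conditions: oxazaborolidine from (S)-α,α-diphenylprolinol and o-tolylboronic acid, protonated with Tf2NH (20 mol %), CH2Cl2, −20 °C to rt
Reagents that add atoms: none
Why: In this catalytic enantioselective Diels–Alder reaction the s-trans enone binds to the cationic boron through the lone pair syn to its α-C–H, a phenyl group of the catalyst covers one face, the diene adds suprafacially to the open Si face of the α-carbon and so sets C6 and C7 (cis fusion) in one event, and the silyloxy group steers its neighbouring CH2 terminus to the β-carbon (para rule), which places the future C6' oxygen correctly.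

Step 3
Reactants: 4 cis-decalone silyl enol ether
Product: 5 (4aR,8aS)-1,1-(ethylenedioxy)-6-(triisopropylsilyloxy)-1,2,3,4,4a,5,8,8a-octahydronaphthalene
Conditions: TMSOCH2CH2OTMS, TMSOTf (5 mol %), CH2Cl2, −78 to −20 °C; pyridine quench
Reagents that add atoms: 1,2-bis(trimethylsilyloxy)ethane, C[Si](C)(C)OCCO[Si](C)(C)C
Why: Aprotic ketalisation with the bis-silyl glycol under silyl triflate catalysis is driven by disiloxane formation and runs cold without water or base, so the epimerisable C7 centre next to the ketone and the hindered silyl enol ether should both be left alone.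

Step 4
Reactants: 5 ketal silyl enol ether
Product: 6 cis-decalin enone ketal (4aR,8aR)-5,5-(ethylenedioxy)-4a,5,6,7,8,8a-hexahydronaphthalen-2(1H)-one
Conditions: Pd(OAc)2 (20 mol %), O2 (1 atm), DMSO, 60 °C
Reagents that add atoms: none
Why: In this Saegusa–Ito oxidation the regiodefined C6'=C5' silyl enol ether is metalated at C5' by the divalent palladium salt and β-hydride loss can only take hydrogen from C4', so the C4'=C5' enone forms without a regioisomer and C6 and C7 are not touched.

Step 5
Reactants: 7 hexan-2-one; 8 methyl glyoxylate
Product: 10 methyl 2-hydroxy-4-oxooctanoate (racemic), via lithium hex-1-en-2-olate 9 (not isolated)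
Conditions: LiN(i-Pr)2, THF, −78 °C; 8 (freshly distilled monomer), −78 °C; AcOH quench
Reagents that add atoms: lithium diisopropylamide, [Li]N(C(C)C)C(C)C (lithium, held only in 9)
Why: In this directed aldol addition kinetic deprotonation of the methyl ketone takes place at CH3, the enolate adds to the very electrophilic aldehyde, and the racemic carbinol centre is removed in step 6.

Step 6
Reactants: 10 methyl 2-hydroxy-4-oxooctanoate
Product: 12 methyl (E)-4-oxooct-2-enoate, via mesylate 11 (not isolated)
Conditions: MsCl, Et3N (2.5 equiv), CH2Cl2, 0 °C to rt
Reagents that add atoms: methanesulfonyl chloride, CS(=O)(=O)Cl (held only in 11)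
Why: Mesylation followed by E1cB elimination through the ketone enolate is a standard aldol dehydration and should give the E alkene, in which acyl and ester groups are trans.

Step 7
Reactants: 12 methyl (E)-4-oxooct-2-enoate
Product: 14 methyl (Z)-3-bromo-4-oxooct-2-enoate, via dibromide 13 (not isolated)
Conditions: Br2, CH2Cl2, 0 °C to rt; then Et3N, 0 °C
Reagents that add atoms: bromine, BrBr
Why: Bromine addition and amine-induced loss of HBr is the classical route to α-bromo enones, the proton next to the ketone (C3–H) is the most acidic so bromide leaves from C2 and bromine stays on C3, and the alkene geometry has no consequence because it is lost in the enolate of step 8.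

Step 8
Reactants: 6 cis-decalin enone ketal; 14 methyl (Z)-3-bromo-4-oxooct-2-enoate
Product: 18 cyclopropane-bridged tricyclooctanone keto ester (C7a' epimers), via lithium dienolate 15 (not isolated), via bromo enolate 16 (not isolated), via bicyclic enolate 17 (not isolated)
Conditions: LiN(i-Pr)2, THF, −78 °C; 14, −78 °C; then DMPU, to rt
Reagents that add atoms: lithium diisopropylamide, [Li]N(C(C)C)C(C)C (lithium, held only in 15 to 17)
Why: The amide base removes a C7' proton of 6 under kinetic control to give cross-conjugated dienolate 15, whose C7' adds to C7a' of 14 (β to the ketone), the α-bromo enolate 16 then adds through C3a' to C4' of the regenerated enone, and the C5' enolate 17 finally displaces bromide from C3a'. The closest known reaction is the bicycloannulation (Michael–Michael–ring closure) of cyclohexenone α'-dienolates with α-halo acrylates to tricyclo[3.2.1.0(2,7)]octan-6-ones, the acceptor here being an α-bromo enone that carries an extra ester. The six-membered ring closes by an intramolecular Michael addition that is 6-exo-trig along the path C7'–C6–C7–C4' (6-endo-trig with respect to ring B), and the cyclopropane closes 3-exo-tet with inversion at C3a'. C7' is set by attack on the convex face of the cis-decalin dienolate (the face of H-6 and H-7, anti to the C6–C5 bond and the dioxolane), the short tether forces C3a' onto the same face of C4', the C3a' configuration is sorted by the reversible second Michael step because only the epimer with bromine anti to C5' can cyclise, C5' is fixed by the geometry of the three-membered ring, and C7a' is left uncontrolled because it becomes sp2 in step 9. The step needs α' rather than γ deprotonation, secured by the cold kinetic base and the hindered tertiary C7–H beside the ketal, and first attack at C7a' rather than addition–elimination at C3a', secured because the ketone is the stronger acceptor, its β-carbon carries only hydrogen, and C3a' is fully substituted.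

Step 9
Reactants: 18 cyclopropane-bridged tricyclooctanone keto ester
Product: 19 bicyclo[2.2.2]octenone ene keto ester
Conditions: DBU (1.5 equiv), toluene, 80 °C
Reagents that add atoms: none
Why: Proposed new method: DBU reversibly removes C7a'–H (α to the ester), and because the C3a'–C5' bond lies nearly parallel to the p orbital of this enolate, whereas C3a'–C4' lies in its nodal plane and C4' could not carry charge, an E1cB-type retro-Michael cleavage should expel C5' as the C6' ketone enolate, driven by loss of ring strain and by conjugation of the new tetrasubstituted C7a'=C3a' alkene with both carbonyl groups; the closest known reaction types are the retro-Michael reaction, the reversal of a Michael-initiated ring closure, and the cyclopropylcarbinyl-to-homoallyl anion opening of acceptor-substituted cyclopropanes, and no stereocentre is created while those at C7a', C3a' and C5' vanish.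

Step 10
Reactants: 19 bicyclo[2.2.2]octenone ene keto ester
Product: 20 3'-butyl-3'-hydroxy lactone (ring form of the keto acid; C3' epimers)
Conditions: LiOH, THF/H2O, 0 °C to rt; then 0.5 M HCl to pH 4, 0 °C
Reagents that add atoms: lithium hydroxide, [Li+].[OH-] (its oxygen)
Why: Saponification of a γ-keto ester is assisted by the neighbouring ketone (hydroxide adds to C3' and the alkoxide attacks the ester), so the hindered ester should cleave under mild conditions, the acid rests in its hydroxy lactone form, and the cold, mild acidification keeps the ketal.

Step 11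
Reactants: 20 3'-butyl-3'-hydroxy lactone
Product: 21 (Z)-3'-butylidene lactone with C6' ketone and C7a ketal
Conditions: TsOH·H2O (5 mol %), toluene, Dean–Stark, reflux
Reagents that add atoms: none
Why: Acid-catalysed dehydration of 3-alkyl-3-hydroxy lactones is the classical entry to alkylidene phthalides and butenolides, azeotropic removal of water protects the ketal, and equilibration through the oxygen-stabilised cation should give the Z isomer, in which the propyl chain avoids C4'–H.

Step 12
Reactants: 21 (Z)-3'-butylidene lactone ketone
Product: 22 (6'R)-alcohol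
Conditions: NaBH4, CeCl3·7H2O, MeOH/THF, −78 °C
Reagents that add atoms: none
Why: In this Luche reduction the strained, unconjugated C6' ketone is far more electrophilic than the conjugated enol lactone, and because C5H2 of ring A hangs over the carbonyl face that looks towards the C6–C7 bridge, hydride should arrive from the side of the flat C7a'=C3a' bridge and push the hydroxyl group towards ring A, which is the 6'R configuration of the target.

Step 13
Reactants: 22 (6'R)-alcohol
Product: 23 C6' tert-butyldimethylsilyl ether
Conditions: TBSOTf, 2,6-lutidine, CH2Cl2, −78 to 0 °C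
Reagents that add atoms: tert-butyldimethylsilyl trifluoromethanesulfonate, CC(C)(C)[Si](C)(C)OS(=O)(=O)C(F)(F)F
Why: Silylation with a silyl triflate and a hindered pyridine base is the standard protection of a crowded secondary alcohol and does not touch a ketone-derived ketal or the enol lactone at low temperature.

Step 14
Reactants: 23 C6' silyl ether ketal
Product: 24 C7a ketone
Conditions: PPTS (20 mol %), acetone/H2O (10:1), 55 °C
Reagents that add atoms: water, O
Why: This mild acid-catalysed dioxolane hydrolysis is tolerated by a hindered secondary silyl ether and by the enol lactone, and C7, now α to a ketone, is safe because only the cis fusion of ring A to the rigid bicyclooctene is free of strain.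

Step 15
Reactants: 24 C7a ketone
Product: 25 C3a-pentanoyl C7a ketone (drawn as its ring enol)
Conditions: pentanoyl chloride, 1H-benzotriazole, i-Pr2NEt, CH2Cl2, rt; then 24, MgBr2·OEt2, i-Pr2NEt, rt
Reagents that add atoms: pentanoyl chloride, CCCCC(=O)Cl
Why: C-acylation of a ketone by soft enolisation with an N-acylbenzotriazole avoids the strong base that would attack the enol lactone, and it goes to C3a because only acylation at the CH2 group gives a diketone that can rest as its magnesium chelate, whereas C7 is tertiary and shielded.

Step 16
Reactants: 25 C3a-pentanoyl C7a ketone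
Product: 26 C7a enol triflate
Conditions: Tf2O, i-Pr2NEt, CH2Cl2, −78 °C
Reagents that add atoms: trifluoromethanesulfonic anhydride, O=S(=O)(C(F)(F)F)OS(=O)(=O)C(F)(F)F
Why: In this O-sulfonylation of a β-diketone enol, six-membered 2-acyl ketones enolise inside the ring, so triflation should take place on the C7a oxygen and give the tetrasubstituted ring enol triflate that keeps the pentanoyl ketone.

Step 17
Reactants: 26 C7a enol triflate
Product: 27 O-silyl ether of the target
Conditions: Pd(PPh3)4 (5 mol %), CO (1 atm), Et3N, MeCN, 60 °C
Reagents that add atoms: carbon monoxide, [C-]#[O+]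
Why: In this carbonylative lactonisation zerovalent palladium inserts into the C7a–OTf bond, CO insertion gives an acylpalladium species that is captured 5-exo by the enolate oxygen of the neighbouring pentanoyl group, as known for o-halo aryl ketones and β-halo enones going to alkylidene lactones, and the Z enolate is favoured because the propyl chain avoids C4H2.

Step 18
Reactants: 27 O-silyl ether of the target
Product: 28 CNP0289078.2 (target)
Conditions: HF·pyridine, THF, 0 °C to rt
Reagents that add atoms: none
Why: Fluoride cleavage of the silyl ether in a buffered acidic medium avoids the basic conditions that open enol lactones, and no stereocentre is touched.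

Compound list
1 | but-3-en-2-one | CC(=O)C=C | starting material
2 | 2-(triisopropylsilyloxy)buta-1,3-diene | C=CC(=C)O[Si](C(C)C)(C(C)C)C(C)C | intermediate
3 | cyclohex-2-en-1-one | O=C1C=CCCC1 | starting material
4 | (4aR,8aS)-6-(triisopropylsilyloxy)-3,4,4a,5,8,8a-hexahydronaphthalen-1(2H)-one, cis-fused (C1 = C7a, C4a = C6, C8a = C7) | O=C1CCC[C@@H]2CC(O[Si](C(C)C)(C(C)C)C(C)C)=CC[C@H]12 | intermediate
5 | (4aR,8aS)-1,1-(ethylenedioxy)-6-(triisopropylsilyloxy)-1,2,3,4,4a,5,8,8a-octahydronaphthalene | O1CCOC12CCC[C@@H]3CC(O[Si](C(C)C)(C(C)C)C(C)C)=CC[C@H]23 | intermediate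
6 | cis-decalin enone ketal, (4aR,8aR)-5,5-(ethylenedioxy)-4a,5,6,7,8,8a-hexahydronaphthalen-2(1H)-one (H-6 and H-7 cis) | O1CCOC12CCC[C@@H]3CC(=O)C=C[C@H]23 | intermediate
7 | hexan-2-one | CCCCC(C)=O | starting material
8 | methyl glyoxylate | COC(=O)C=O | starting material
9 | lithium hex-1-en-2-olate | CCCCC(=C)O[Li] | intermediate (not isolated)
10 | methyl 2-hydroxy-4-oxooctanoate, racemic | CCCCC(=O)CC(O)C(=O)OC | intermediate
11 | methyl 2-(methylsulfonyloxy)-4-oxooctanoate, racemic | CCCCC(=O)CC(OS(C)(=O)=O)C(=O)OC | intermediate (not isolated)
12 | methyl (E)-4-oxooct-2-enoate | CCCCC(=O)/C=C/C(=O)OC | intermediate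
13 | methyl (2R*,3S*)-2,3-dibromo-4-oxooctanoate, racemic anti adduct (one enantiomer drawn) | CCCCC(=O)[C@H](Br)[C@H](Br)C(=O)OC | intermediate (not isolated)
14 | methyl (Z)-3-bromo-4-oxooct-2-enoate | CCCCC(=O)/C(Br)=C/C(=O)OC | intermediate
15 | lithium cross-conjugated dienolate of 6 (C7'=C6'(OLi)–C5'=C4') | O1CCOC12CCC[C@@H]3C=C(O[Li])C=C[C@H]23 | intermediate (not isolated)
16 | first Michael adduct, lithium α-bromo enolate; new C7'–C7a' bond on the H-6 face, ring B enone restored | O1CCOC12CCC[C@@H]3[C@@H](C(C(=O)OC)C(Br)=C(O[Li])CCCC)C(=O)C=C[C@H]23 | intermediate (not isolated)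
17 | second Michael adduct, bicyclo[2.2.2]octene lithium C5' enolate; bromine on C3a' points to the C6–C7 bridge | O1CCOC12CCC[C@@H]3[C@H]4C(C(=O)OC)[C@](Br)(C(=O)CCCC)[C@H](C=C4O[Li])[C@H]23 | intermediate (not isolated)
18 | tricyclo[3.2.1.0(2,7)]octan-6-one fused to ketal-bearing ring A; cyclopropane C3a'–C4'–C5', pentanoyl on C3a', CO2Me on C7a' (both epimers), C6' ketone; C6, C7, C7', C4' as in the target | O1CCOC12CCC[C@@H]3[C@H]4C(C(=O)OC)[C@@]5(C(=O)CCCC)[C@H]([C@H]5C4=O)[C@H]23 | intermediate
19 | bicyclo[2.2.2]oct-5-en-2-one with C7a'(CO2Me)=C3a'(pentanoyl), C6' ketone, C5'H2 and ring A ketal; ring A syn to the C5'–C6' bridge | O1CCOC12CCC[C@@H]3[C@H]4C(C(=O)OC)=C(C(=O)CCCC)[C@H](CC4=O)[C@H]23 | intermediate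
20 | 3'-butyl-3'-hydroxy butenolide (ring form of the keto acid, both C3' epimers), C6' ketone, ring A ketal | O1CCOC12CCC[C@@H]3[C@H]4C5=C(C(O)(CCCC)OC5=O)[C@H](CC4=O)[C@H]23 | intermediate
21 | (Z)-3'-butylidene butenolide, C6' ketone, ring A ketal | O1CCOC12CCC[C@@H]3[C@H]4C5=C(/C(=C/CCC)OC5=O)[C@H](CC4=O)[C@H]23 | intermediate
22 | (6'R)-alcohol, hydroxyl syn to ring A and anti to the alkene bridge | O1CCOC12CCC[C@@H]3[C@H]4C5=C(/C(=C/CCC)OC5=O)[C@H](C[C@H]4O)[C@H]23 | intermediate
23 | C6' tert-butyldimethylsilyl ether of 22 | O1CCOC12CCC[C@@H]3[C@H]4C5=C(/C(=C/CCC)OC5=O)[C@H](C[C@H]4O[Si](C)(C)C(C)(C)C)[C@H]23 | intermediate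
24 | C7a ketone (ring A cyclohexanone) | O=C1CCC[C@@H]2[C@H]3C4=C(/C(=C/CCC)OC4=O)[C@H](C[C@H]3O[Si](C)(C)C(C)(C)C)[C@H]12 | intermediate
25 | C3a-pentanoyl C7a ketone, drawn as the chelated ring enol | OC1=C(C(=O)CCCC)CC[C@@H]2[C@H]3C4=C(/C(=C/CCC)OC4=O)[C@H](C[C@H]3O[Si](C)(C)C(C)(C)C)[C@H]12 | intermediate
26 | C7a enol triflate with pentanoyl on C3a | FC(F)(F)S(=O)(=O)OC1=C(C(=O)CCCC)CC[C@@H]2[C@H]3C4=C(/C(=C/CCC)OC4=O)[C@H](C[C@H]3O[Si](C)(C)C(C)(C)C)[C@H]12 | intermediate
27 | C6' O-tert-butyldimethylsilyl ether of the target, both (Z)-butylidene lactones in place | CCC/C=C1\OC(=O)C2=C1CC[C@@H]1[C@H]3C4=C(/C(=C/CCC)OC4=O)[C@H](C[C@H]3O[Si](C)(C)C(C)(C)C)[C@H]21 | intermediate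
28 | CNP0289078.2, (6S,7R,4'R,6'R,7'S; 3Z,3'Z) in the numbering of the plan | CCC/C=C1\OC(=O)C2=C1CC[C@@H]1[C@H]3C4=C(/C(=C/CCC)OC4=O)[C@H](C[C@H]3O)[C@H]21 | target

Total step count: 18. Longest linear sequence: 15 steps (steps 1 to 4 and 8 to 18). Steps 5 to 7 form the side branch.

Steps most likely to fail

Step 9 (proposed new method). Deprotonation at C7a' may be too slow next to enolisation of the pentanoyl chain. The ester enolate may also fail to fragment, so that the cyclopropane persists or the material degrades on forcing. The fallback uses known chemistry, sets out from 6 and comes back at 19.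
- Dienolate 15 is silylated with TBSCl to the 2-silyloxy diene F1.
- Lithiated methyl propiolate (n-BuLi, THF, −78 °C) is added to pentanal to give methyl 4-hydroxyoct-2-ynoate F2.
- Dess–Martin periodinane oxidises F2 to methyl 4-oxooct-2-ynoate F3.
- A thermal Diels–Alder reaction of F1 with F3 (toluene, 60 °C) joins C7', the diene terminus next to the silyloxy carbon, to the alkyne carbon β to the ketone. It takes place on the face anti to ring A and gives the bicyclo[2.2.2]octadiene silyl enol ether F4.
- HF·pyridine cleaves the silyl enol ether of F4 to 19.

Step 8. Several processes can compete with the cascade: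
- proton transfer from the acidic CH2 group of the acceptor to the dienolate;
- loss of HBr from the acceptor;
- attack at C3a' with expulsion of bromide;
- stalling after the first Michael addition.

The fallback forms the same bonds in two separate stages, sets out from 6 and 14, and comes back at 18. The 2-silyloxy diene F1 described above is heated with 14 (toluene, 80 °C). This Diels–Alder reaction places the ketone endo and therefore the bromine anti to the enol ether bridge, and gives the bromo bicyclo[2.2.2]octene silyl enol ether F5. TBAF (THF, −20 °C) then frees the C5' enolate, which closes the cyclopropane by 3-exo-tet displacement to 18.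

Step 17. The acylpalladium intermediate may be consumed by decarbonylation, reduction or adventitious water before the ketone enolises. Oxygen trapping may also be too slow. The fallback separates carbonylation from ring closure, sets out from 26 and comes back at 27.
- Methoxycarbonylation (Pd(OAc)2/dppp, CO, MeOH, Et3N, DMF, 60 °C) gives the C7a methyl ester F6.
- LiOH hydrolyses this ester and opens the primed enol lactone, and mild acidification gives the bis(hydroxy lactone) F7.
- Double enol lactonisation with Ac2O and NaOAc at 90 °C closes both (Z)-butylidene lactones to 27.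

Further compounds
F1 | step 9 | tert-butyldimethylsilyl dienol ether of 6 (2-silyloxy diene C7'=C6'–C5'=C4') | O1CCOC12CCC[C@@H]3C=C(O[Si](C)(C)C(C)(C)C)C=C[C@H]23
F2 | step 9 | methyl 4-hydroxyoct-2-ynoate (racemic) | CCCCC(O)C#CC(=O)OC
F3 | step 9 | methyl 4-oxooct-2-ynoate | CCCCC(=O)C#CC(=O)OC
F4 | step 9 | bicyclo[2.2.2]octadiene silyl enol ether with C7a'(CO2Me)=C3a'(pentanoyl) | O1CCOC12CCC[C@@H]3[C@H]4C(C(=O)OC)=C(C(=O)CCCC)[C@H](C=C4O[Si](C)(C)C(C)(C)C)[C@H]23
F5 | step 8 | bromo bicyclo[2.2.2]octene silyl enol ether (pentanoyl endo, bromine and ester towards the C6–C7 bridge) | O1CCOC12CCC[C@@H]3[C@H]4[C@@H](C(=O)OC)[C@](Br)(C(=O)CCCC)[C@H](C=C4O[Si](C)(C)C(C)(C)C)[C@H]23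
F6 | step 17 | C7a methyl ester with pentanoyl on C3a | COC(=O)C1=C(C(=O)CCCC)CC[C@@H]2[C@H]3C4=C(/C(=C/CCC)OC4=O)[C@H](C[C@H]3O[Si](C)(C)C(C)(C)C)[C@H]12
F7 | step 17 | bis(3-butyl-3-hydroxy lactone), C3 and C3' epimers | CCCCC1(O)OC(=O)C2=C1CC[C@@H]1[C@H]3C4=C(C(O)(CCCC)OC4=O)[C@H](C[C@H]3O[Si](C)(C)C(C)(C)C)[C@H]21
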